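**Retrosynthetic overview**
1. Kazinol N (16) comes from its bis-MOM ether 15 by acetal cleavage in the last step.
2. 15 comes from iodochromene 14, alkyl iodide 6 and prenylB(pin) in one Pd/norbornene relay that makes both the C6–CH2 bond of the 1,3-diarylpropane and the C5–prenyl bond (the new step).
3. 14 comes from aryl propargyl ether 11 by Claisen rearrangement and oxa-6π closure; 11 comes from 5-iodosalicylaldehyde 7 by MOM protection, Dakin oxidation and O-propargylation.
4. 6 comes from 4-hydroxy-2-methoxybenzaldehyde 1 by MOM protection, Wittig olefination, hydrogenation, LiAlH4 reduction and Appel iodination.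
5. Ring order: benzene rings A and B are bought; the pyran ring is the only ring built (step 9), before the fragments are joined (step 10).

Assumption: the target as drawn has no stereocentre and no stereogenic alkene, so it is achiral and "single enantiomer" is taken to mean the constitution given.

**Route**

Step 1
Reactants: 1 4-hydroxy-2-methoxybenzaldehyde
Product: 2 2-methoxy-4-(methoxymethoxy)benzaldehyde
Conditions: MOMCl, iPr2NEt, CH2Cl2, 0 °C to rt
Reagents that add atoms: chloromethyl methyl ether (MOMCl), COCCl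
Why: O-alkylation of the acidic phenol (Williamson-type acetal formation) gives a MOM ether that is stable to the ylide, hydride, hydrogenation and palladium steps that follow.

Step 2
Reactants: 2 2-methoxy-4-(methoxymethoxy)benzaldehyde
Product: 3 ethyl (2E)-3-[2-methoxy-4-(methoxymethoxy)phenyl]prop-2-enoate
Conditions: Ph3P=CHCO2Et, toluene, 90 °C
Reagents that add atoms: (ethoxycarbonylmethylene)triphenylphosphorane, CCOC(=O)C=P(c1ccccc1)(c1ccccc1)c1ccccc1
Why: Wittig olefination with a stabilised ylide gives the E-cinnamate and adds the two missing chain carbons (the alkene geometry is erased in step 3).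

Step 3
Reactants: 3 ethyl (2E)-3-[2-methoxy-4-(methoxymethoxy)phenyl]prop-2-enoate
Product: 4 ethyl 3-[2-methoxy-4-(methoxymethoxy)phenyl]propanoate
Conditions: H2 (1 atm), Pd/C (10 wt %), EtOAc, rt
Reagents that add atoms: none
Why: Heterogeneous catalytic hydrogenation saturates the conjugated alkene and leaves the ester, aryl ether and MOM acetal alone.

Step 4
Reactants: 4 ethyl 3-[2-methoxy-4-(methoxymethoxy)phenyl]propanoate
Product: 5 3-[2-methoxy-4-(methoxymethoxy)phenyl]propan-1-ol
Conditions: LiAlH4, THF, 0 °C; aqueous work-up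
Reagents that add atoms: none
Why: Hydride reduction of the ester gives the primary alcohol.

Step 5
Reactants: 5 3-[2-methoxy-4-(methoxymethoxy)phenyl]propan-1-ol
Product: 6 1-(3-iodopropyl)-2-methoxy-4-(methoxymethoxy)benzene
Conditions: I2, PPh3, imidazole, CH2Cl2, 0 °C to rt
Reagents that add atoms: iodine, II
Why: Appel-type iodination (SN2 displacement of the alkoxyphosphonium by iodide) proceeds under imidazole buffering, which keeps the MOM acetal intact.

Step 6
Reactants: 7 2-hydroxy-5-iodobenzaldehyde
Product: 8 5-iodo-2-(methoxymethoxy)benzaldehyde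
Conditions: MOMCl, iPr2NEt, CH2Cl2, 0 °C to rt
Reagents that add atoms: chloromethyl methyl ether (MOMCl), COCCl
Why: MOM protection (O-alkylation) masks the oxygen para to iodine, which becomes the free C8 hydroxyl of the target.

Step 7
Reactants: 8 5-iodo-2-(methoxymethoxy)benzaldehyde
Product: 10 5-iodo-2-(methoxymethoxy)phenol, via aryl formate 9 (not isolated)
Conditions: mCPBA (1.3 equiv), CH2Cl2, 0 °C to rt; aq. Na2S2O3/NaHCO3 wash; then K2CO3 (0.2 equiv), MeOH, rt
Reagents that add atoms: 3-chloroperoxybenzoic acid (mCPBA), OOC(=O)c1cccc(Cl)c1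
Why: Baeyer–Villiger (Dakin-type) oxidation, in which the electron-rich ortho-alkoxy aryl group migrates to give formate 9, followed by methanolysis, fixes the second oxygen meta to iodine without any regiochemical ambiguity.

Step 8
Reactants: 10 5-iodo-2-(methoxymethoxy)phenol
Product: 11 4-iodo-1-(methoxymethoxy)-2-[(2-methylbut-3-yn-2-yl)oxy]benzene
Conditions: 3-chloro-3-methylbut-1-yne (1.5 equiv), DBU (1.6 equiv), CuCl2·2H2O (1 mol %), MeCN, 0 °C to rt
Reagents that add atoms: 3-chloro-3-methylbut-1-yne, CC(C)(Cl)C#C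
Why: Copper-catalysed propargylic etherification of the phenoxide with the tertiary propargylic chloride gives the hindered tertiary aryl ether that a simple SN2 reaction cannot make.

Step 9
Reactants: 11 4-iodo-1-(methoxymethoxy)-2-[(2-methylbut-3-yn-2-yl)oxy]benzene
Product: 14 5-iodo-8-(methoxymethoxy)-2,2-dimethyl-2H-chromene, via allenylphenol 12 (not isolated), via o-quinone methide 13 (not isolated)
Conditions: o-xylene, 145 °C (sealed tube), 12 h
Reagents that add atoms: none
Why: Aromatic propargyl Claisen rearrangement to the only free ortho carbon gives allenylphenol 12, a 1,5-hydrogen shift gives o-quinone methide 13, and oxa-6π electrocyclisation closes the pyran ring with the iodine placed at C5.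

Step 10
Reactants: 14 5-iodo-8-(methoxymethoxy)-2,2-dimethyl-2H-chromene; 6 1-(3-iodopropyl)-2-methoxy-4-(methoxymethoxy)benzene
Product: 15 8-(methoxymethoxy)-6-{3-[2-methoxy-4-(methoxymethoxy)phenyl]propyl}-2,2-dimethyl-5-(3-methylbut-2-en-1-yl)-2H-chromene
Conditions: Pd(OAc)2 (10 mol %), P(2-furyl)3 (25 mol %), norbornene (2 equiv), 6 (1.5 equiv), Cs2CO3 (4 equiv), H2O (5 equiv), MeCN, 85 °C; prenylB(pin) (1.5 equiv) added by syringe pump over 6 h
Reagents that add atoms: 3-methylbut-2-en-1-ylboronic acid pinacol ester (prenylB(pin)), CC(C)=CCB1OC(C)(C)C(C)(C)O1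
Why: Proposed new method: a three-component Pd/norbornene (Catellani-type) relay in which zerovalent palladium adds into the C5–I bond of 14, the arylpalladium inserts norbornene and palladates the only free ortho C–H (C6) to a five-membered palladacycle, primary iodide 6 alkylates that carbon through a tetravalent palladium intermediate, norbornene is extruded once both ortho positions are filled, and the doubly ortho-substituted aryl divalent palladium iodide is then terminated by transmetallation with slowly added prenylB(pin) and reductive elimination at the unsubstituted allyl terminus (linear prenyl favoured by the two ortho substituents), the closest known reactions being Catellani ortho-alkylation with ipso Suzuki termination by aryl boron reagents and the linear-selective Suzuki–Miyaura prenylation of aryl halides, neither of which has been shown with an allyl boron terminus in the relay or on a 2H-chromene iodide.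

Step 11
Reactants: 15 8-(methoxymethoxy)-6-{3-[2-methoxy-4-(methoxymethoxy)phenyl]propyl}-2,2-dimethyl-5-(3-methylbut-2-en-1-yl)-2H-chromene
Product: 16 kazinol N
Conditions: 3 M aq. HCl, MeOH, 40 °C
Reagents that add atoms: none
Why: Acid-catalysed transacetalisation to methanol removes both MOM groups, while the aryl methyl ether is inert and the prenyl group has no ortho hydroxyl to cyclise onto.

**Compound list**
1 | 4-hydroxy-2-methoxybenzaldehyde | COc1cc(O)ccc1C=O | starting material
2 | 2-methoxy-4-(methoxymethoxy)benzaldehyde | COCOc1ccc(C=O)c(OC)c1 | intermediate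
3 | ethyl (2E)-3-[2-methoxy-4-(methoxymethoxy)phenyl]prop-2-enoate | CCOC(=O)/C=C/c1ccc(OCOC)cc1OC | intermediate
4 | ethyl 3-[2-methoxy-4-(methoxymethoxy)phenyl]propanoate | CCOC(=O)CCc1ccc(OCOC)cc1OC | intermediate
5 | 3-[2-methoxy-4-(methoxymethoxy)phenyl]propan-1-ol | OCCCc1ccc(OCOC)cc1OC | intermediate
6 | 1-(3-iodopropyl)-2-methoxy-4-(methoxymethoxy)benzene | ICCCc1ccc(OCOC)cc1OC | intermediate
7 | 2-hydroxy-5-iodobenzaldehyde | O=Cc1cc(I)ccc1O | starting material
8 | 5-iodo-2-(methoxymethoxy)benzaldehyde | COCOc1ccc(I)cc1C=O | intermediate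
9 | 5-iodo-2-(methoxymethoxy)phenyl formate (not isolated) | COCOc1ccc(I)cc1OC=O | intermediate
10 | 5-iodo-2-(methoxymethoxy)phenol | COCOc1ccc(I)cc1O | intermediate
11 | 4-iodo-1-(methoxymethoxy)-2-[(2-methylbut-3-yn-2-yl)oxy]benzene | COCOc1ccc(I)cc1OC(C)(C)C#C | intermediate
12 | 3-iodo-6-(methoxymethoxy)-2-(3-methylbuta-1,2-dien-1-yl)phenol (not isolated) | COCOc1ccc(I)c(C=C=C(C)C)c1O | intermediate
13 | (6E)-5-iodo-2-(methoxymethoxy)-6-(3-methylbut-2-en-1-ylidene)cyclohexa-2,4-dien-1-one (not isolated) | O=C1C(OCOC)=CC=C(I)/C1=C/C=C(C)C | intermediate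
14 | 5-iodo-8-(methoxymethoxy)-2,2-dimethyl-2H-chromene | COCOc1ccc(I)c2c1OC(C)(C)C=C2 | intermediate
15 | 8-(methoxymethoxy)-6-{3-[2-methoxy-4-(methoxymethoxy)phenyl]propyl}-2,2-dimethyl-5-(3-methylbut-2-en-1-yl)-2H-chromene | COCOc1ccc(CCCc2cc(OCOC)c3OC(C)(C)C=Cc3c2CC=C(C)C)c(OC)c1 | intermediate
16 | kazinol N | COc1cc(O)ccc1CCCc1cc(O)c2c(c1CC=C(C)C)C=CC(C)(C)O2 | target

**Step count**
Total: 11 steps. Longest linear sequence: 7 steps (steps 1–5, 10, 11).

**Three steps most likely to fail**

Step 10 (the proposed new relay). The risks are direct ipso prenylation before norbornene insertion, interference from the chromene alkene, and branched prenyl coupling. The fallback uses known chemistry only; it sets out from 10 (and uses 6) and comes back at 15. Phenol 10 is brominated para to the hydroxyl (NBS, MeCN, 0 °C) to give 4-bromo-5-iodo-2-(methoxymethoxy)phenol F1. O-propargylation as in step 8 gives 1-bromo-2-iodo-5-(methoxymethoxy)-4-[(2-methylbut-3-yn-2-yl)oxy]benzene F2. Heating as in step 9 passes through 4-bromo-3-iodo-6-(methoxymethoxy)-2-(3-methylbuta-1,2-dien-1-yl)phenol F3 and (6E)-4-bromo-5-iodo-2-(methoxymethoxy)-6-(3-methylbut-2-en-1-ylidene)cyclohexa-2,4-dien-1-one F4 to give 6-bromo-5-iodo-8-(methoxymethoxy)-2,2-dimethyl-2H-chromene F5. An iodide-selective Suzuki–Miyaura prenylation (prenylB(pin), PdCl2(dppf), K3PO4, THF/H2O, 50 °C) gives 6-bromo-8-(methoxymethoxy)-2,2-dimethyl-5-(3-methylbut-2-en-1-yl)-2H-chromene F6. Zinc insertion into 6 (Zn dust, LiCl, THF, 40 °C) gives {3-[2-methoxy-4-(methoxymethoxy)phenyl]propyl}zinc iodide F7, and Negishi coupling of F6 with F7 (Pd(OAc)2, SPhos, THF, 50 °C) gives 15.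

Step 9 (Claisen/electrocyclisation). The [3,3] shift has to deliver carbon to the position squeezed between the ether oxygen and the iodine, at a temperature where the C–I bond and the MOM acetal are under stress. The fallback sets out from 10 and comes back at 14, so it also bypasses 11. Phenol 10 is condensed with 3-methylbut-2-enal in a boron-templated ortho-specific reaction (PhB(OH)2, propionic acid cat., toluene, reflux, Dean–Stark). This forms racemic 5-iodo-8-(methoxymethoxy)-4-(2-methylprop-1-en-1-yl)-2-phenyl-4H-1,3,2-benzodioxaborine F8, which fragments in the flask to the same o-quinone methide 13 and electrocyclises to 14.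

Step 11 (global MOM removal). Brønsted acid could hydrate or oligomerise the chromene or prenyl alkenes. The fallback sets out from 15 and comes back at 16. The acetals are exchanged for silyl ethers without protic acid (TESOTf, 2,2'-bipyridyl, CH2Cl2, 0 °C to rt) to give 6-{3-[2-methoxy-4-(triethylsilyloxy)phenyl]propyl}-2,2-dimethyl-5-(3-methylbut-2-en-1-yl)-8-(triethylsilyloxy)-2H-chromene F9, which is desilylated with fluoride (TBAF, THF, 0 °C) to 16.

**Further compounds**
F1 | step 10 | 4-bromo-5-iodo-2-(methoxymethoxy)phenol | COCOc1cc(Br)c(I)cc1O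
F2 | step 10 | 1-bromo-2-iodo-5-(methoxymethoxy)-4-[(2-methylbut-3-yn-2-yl)oxy]benzene | COCOc1cc(Br)c(I)cc1OC(C)(C)C#C
F3 | step 10 | 4-bromo-3-iodo-6-(methoxymethoxy)-2-(3-methylbuta-1,2-dien-1-yl)phenol | COCOc1cc(Br)c(I)c(C=C=C(C)C)c1O
F4 | step 10 | (6E)-4-bromo-5-iodo-2-(methoxymethoxy)-6-(3-methylbut-2-en-1-ylidene)cyclohexa-2,4-dien-1-one | O=C1C(OCOC)=CC(Br)=C(I)/C1=C/C=C(C)C
F5 | step 10 | 6-bromo-5-iodo-8-(methoxymethoxy)-2,2-dimethyl-2H-chromene | COCOc1cc(Br)c(I)c2c1OC(C)(C)C=C2
F6 | step 10 | 6-bromo-8-(methoxymethoxy)-2,2-dimethyl-5-(3-methylbut-2-en-1-yl)-2H-chromene | COCOc1cc(Br)c(CC=C(C)C)c2c1OC(C)(C)C=C2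
F7 | step 10 | {3-[2-methoxy-4-(methoxymethoxy)phenyl]propyl}zinc iodide | COCOc1ccc(CCC[Zn]I)c(OC)c1
F8 | step 9 | 5-iodo-8-(methoxymethoxy)-4-(2-methylprop-1-en-1-yl)-2-phenyl-4H-1,3,2-benzodioxaborine (racemic) | COCOc1ccc(I)c2c1OB(c1ccccc1)OC2C=C(C)C
F9 | step 11 | 6-{3-[2-methoxy-4-(triethylsilyloxy)phenyl]propyl}-2,2-dimethyl-5-(3-methylbut-2-en-1-yl)-8-(triethylsilyloxy)-2H-chromene | CC[Si](CC)(CC)Oc1ccc(CCCc2cc(O[Si](CC)(CC)CC)c3OC(C)(C)C=Cc3c2CC=C(C)C)c(OC)c1
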